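# Synthesis plan for CNP0229130.1 (compound 16)

Locants: ring A = 4-hydroxy-3,5-dimethoxyphenyl with the chain C7–C8–C9; ring B = the 2,6-dimethoxyphenoxy ring bonded through O4′ to C8, with the chain C7′–C8′–C9′. CIP analysis of the SMILES gives 7S, 8R (erythro, i.e. anti) and 8′S.

## The problem

Compound 16 is an 8-O-4′ neolignan. Ring A carries the glycerol chain C7–C8–C9, and the oxygen on C8 (O4′) is the phenol oxygen of ring B, which sits between two methoxy groups and has a (2S)-2,3-dihydroxypropyl chain in the para position. The bond that resists formation is C8–O4′: a secondary alkyl aryl ether to a di-ortho-substituted, electron-rich phenol, at a carbon flanked by an ionisable benzylic carbinol (C7) and a hydroxymethyl group (C9). C7 (S) and C8 (R) are vicinal and can control each other, but C8′ (S) is insulated by ring B and must be set on its own. The C7–O/C8–O pattern is a dissonant 1,2-dioxygenation, so a C7–C8 bond from a carbonyl carbon needs C8 to act as an oxygen-bearing carbon nucleophile. C7–OH is a p-hydroxybenzyl alcohol: acid (benzylic cation) or hot base (quinone methide) would scramble C7, and both trialkoxyarenes are sensitive to oxidants, so the end of the route has to be mild and non-acidic. The feature that the plan exploits is that C8 carries both O4′ and the one-carbon arm C9H2OH. The array O4′–C8–C9 is therefore the imprint of an aryl propargyl ether: C8 can be delivered as the γ-carbon of an (E)-γ-aryloxyallylboronate, C9 is the stump of the vinyl group that allylation leaves, and the anti C7/C8 relation is what the chair transition state of an E-allylboronate gives.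

## Retrosynthesis

**16 ⇒ 12.** No skeletal bond of 16 is cut. C9 is read as the internal carbon of a vinyl group (C9=C10, one carbon more than the target), and the ring A phenol and the C8′/C9′ diol are read as acetates. This makes C8 an allylic carbon and opens the allylmetal disconnection; keeping C9 as an ester would lead back to the aldol manifold. The forward reaction must cleave a terminal alkene next to two electron-rich rings, reduce the resulting β-hydroxy aldehyde before it can undergo retro-aldol cleavage, and remove three acetates with mild base only.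

**12 ⇒ 9 + 10.** The C7–C8 bond is cut between aldehyde 9 and (E)-γ-aryloxyallylboronate 10. The neighbouring cuts are weaker: O4′–C8 asks the hindered phenoxide for an SN2 reaction at a secondary carbon, and C1–C7 asks for 1,2-induction in an aryl-metal addition to an epimerisable α-aryloxy aldehyde. Both stereocentres of the vicinal pair disappear in this cut, and the two fragments carry all the carbons and the hindered ether. The forward reaction must be anti-selective (from the E geometry and a closed transition state) and must select one face of the aldehyde (from a chiral Brønsted acid).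

**10 ⇒ 7 ⇒ 6.** Allylboronate 10 is the alkene isomer of 1-alkenylboronate 7, which comes from terminal alkyne 6 by cutting the C–B bond. The E-enol ether geometry is thus taken from a trans-selective alkene transposition and not from an enol ether olefination. The forward reactions are an anti-Markovnikov syn hydroboration and an isomerisation that stops at the allylboronate.

**6 ⇒ 5 ⇒ 4 ⇒ 3.** The acetates are removed, and the C9′–O bond of diol 5 is cut back to racemic epoxide 4 and then to alkene 3. C8′ is set by a hydrolytic kinetic resolution of a terminal epoxide. Asymmetric dihydroxylation of an allylarene is a poor alternative, and a chiral-pool glycidyl unit would need the ring B phenol protected and released again.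

**3 ⇒ 1 + 2.** The O4′–C8 bond is cut where C8 is still an unhindered primary propargylic carbon of bromide 2, so the difficult ether becomes a simple phenol alkylation of 1. The propargyl group also protects the ring B phenol for the whole route, and all three carbons of 2 are put to use (C8, C9 and the carbon excised in step 8).

**9 ⇒ 8.** Acetylation of syringaldehyde 8. The acetate turns the para oxygen from a donor into a weak acceptor, which raises the electrophilicity of the aldehyde and lowers the ring's sensitivity to ozone, and it leaves in the same final methanolysis as the other acetates.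

## Roads not taken

**Alternative 1:** (the most obvious) cut C8–O4′ late. Cinnamate A1 is converted by Sharpless asymmetric dihydroxylation into threo diol A2, whose C8 oxygen is activated (Mitsunobu conditions or an α-sulfonate) and displaced with inversion by phenol A3 to give erythro ester A4, which is then reduced.
- The nucleophile is a di-ortho-substituted phenoxide attacking a secondary carbon.
- The neighbouring C7 oxygen can close a cis-glycidate or ionise, so regio- and stereochemical leakage is built into the mechanism unless C7–OH is protected separately.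
- The route needs olefination, dihydroxylation, activation, protection, displacement, reduction and deprotections, against three steps from 7 and 9 in the chosen plan.
- It also needs the free phenol A3, whose oxygen must be masked and released around the C8′ chemistry. In the chosen plan that oxygen is masked by the group that becomes C8–C9.

**Alternative 2:** cut C7–C8 in natural polarity and set both centres in one reduction. Racemic β-keto ester A5 (from A3 by O-alkylation) would undergo Noyori-type transfer hydrogenation with dynamic kinetic resolution.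
- This is attractive as a single event, but the closest precedents (α-alkoxy β-keto esters) favour the syn alcohol, here threo ester A6, which is the wrong relative configuration.
- Correcting this configuration afterwards means inverting C8.
- Auxiliary-based anti glycolate aldols would form the same bond with stoichiometric chirality and two extra steps.

**Alternative 3:** the biomimetic union. Oxidative (chemical or anodic) cross-coupling of sinapyl alcohol A7 at C8 with the phenoxyl radical of A3 gives quinone methide A8, and water then adds to C7.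
- This forms the hindered ether without a substitution, but the C8 radical is planar and there is no handle for absolute control.
- With C8′ already S, the product would be a pair of remote diastereomers that cannot be expected to separate.
- The homo-coupling of A7 competes, and the hydration of A8 is only moderately erythro-selective.

Key step: step 7

Assumption: the sense of induction of the two chiral catalysts is taken from their closest substrates ((R,R)-(salen)Co(OAc) hydrolyses the (S)-enantiomer of a 2-alkyloxirane; (R)-TRIP directs pinacol allylboronates to the re face of an aryl aldehyde); if either is opposite here, the antipodal catalyst is used.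

Compounds 1, 2 and 8 are commercial.

## Route

Step 1
Reactants: 1 4-allyl-2,6-dimethoxyphenol (methoxyeugenol); 2 3-bromoprop-1-yne (propargyl bromide)
Product: 3 1,3-dimethoxy-5-(prop-2-en-1-yl)-2-(prop-2-yn-1-yloxy)benzene
Conditions: K2CO3, acetone, 55 °C
Reagents that add atoms: none
Why: Williamson ether synthesis; the hindered phenoxide meets an unhindered primary propargylic bromide, so the O4′–C8 bond is formed at the one stage where it is an easy SN2 reaction.

Step 2
Reactants: 3 1,3-dimethoxy-5-(prop-2-en-1-yl)-2-(prop-2-yn-1-yloxy)benzene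
Product: 4 rac-2-{[3,5-dimethoxy-4-(prop-2-yn-1-yloxy)phenyl]methyl}oxirane
Conditions: mCPBA, NaHCO3, CH2Cl2, 0 °C → rt
Reagents that add atoms: 3-chloroperoxybenzoic acid (mCPBA), OOC(=O)c1cccc(Cl)c1
Why: Prilezhaev epoxidation; the terminal alkene reacts far faster with a peracid than the terminal alkyne, and the buffer protects the epoxide.

Step 3
Reactants: 4 rac-2-{[3,5-dimethoxy-4-(prop-2-yn-1-yloxy)phenyl]methyl}oxirane
Product: 5 (2S)-3-[3,5-dimethoxy-4-(prop-2-yn-1-yloxy)phenyl]propane-1,2-diol
Conditions: (R,R)-(salen)Co(OAc) (0.5 mol %; salen = N,N′-bis(3,5-di-tert-butylsalicylidene)cyclohexane-1,2-diamine dianion), H2O (0.45 equiv), THF, 0 °C → rt; chromatography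
Reagents that add atoms: water, O
Why: Jacobsen hydrolytic kinetic resolution; water opens the faster-reacting (S)-epoxide at its terminal carbon, so C8′ keeps its configuration and becomes the S carbinol. Conversion is kept below one half so that the diol should stay of high enantiomeric purity, and the unreacted (R)-enantiomer of 4 is removed by chromatography.

Step 4
Reactants: 5 (2S)-3-[3,5-dimethoxy-4-(prop-2-yn-1-yloxy)phenyl]propane-1,2-diol
Product: 6 (2S)-3-[3,5-dimethoxy-4-(prop-2-yn-1-yloxy)phenyl]propane-1,2-diyl diacetate
Conditions: Ac2O, pyridine, DMAP (cat.), CH2Cl2, rt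
Reagents that add atoms: acetic anhydride, CC(=O)OC(C)=O
Why: Standard acylation; acetates tolerate the borane, the iridium hydride, the chiral acid and ozone, and leave under the mild base that ends the route.

Step 5
Reactants: 6 (2S)-3-[3,5-dimethoxy-4-(prop-2-yn-1-yloxy)phenyl]propane-1,2-diyl diacetate
Product: 7 (2S)-3-(3,5-dimethoxy-4-{[(2E)-3-(4,4,5,5-tetramethyl-1,3,2-dioxaborolan-2-yl)prop-2-en-1-yl]oxy}phenyl)propane-1,2-diyl diacetate
Conditions: pinacolborane (1.5 equiv), Cy2BH (10 mol %), THF, rt
Reagents that add atoms: pinacolborane, CC1(C)OBOC1(C)C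
Why: Dialkylborane-catalysed hydroboration of a terminal alkyne; syn anti-Markovnikov addition of Cy2BH followed by alkenyl transfer to pinacolborane should give the (E)-1-alkenylboronate, and neither borane reduces acetates at room temperature.

Step 6
Reactants: 8 4-hydroxy-3,5-dimethoxybenzaldehyde (syringaldehyde)
Product: 9 4-formyl-2,6-dimethoxyphenyl acetate
Conditions: Ac2O, pyridine, rt
Reagents that add atoms: acetic anhydride, CC(=O)OC(C)=O
Why: Phenol acetylation; the acetate makes the aldehyde more electrophilic for step 7 and the ring less prone to ozone attack in step 8.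

Step 7
Reactants: 7 (2S)-3-(3,5-dimethoxy-4-{[(2E)-3-(4,4,5,5-tetramethyl-1,3,2-dioxaborolan-2-yl)prop-2-en-1-yl]oxy}phenyl)propane-1,2-diyl diacetate; 9 4-formyl-2,6-dimethoxyphenyl acetate
Product: 12 (2S)-3-[4-({(1S,2R)-1-[4-(acetyloxy)-3,5-dimethoxyphenyl]-1-hydroxybut-3-en-2-yl}oxy)-3,5-dimethoxyphenyl]propane-1,2-diyl diacetate, via (E)-γ-aryloxyallylboronate 10 (not isolated), via pinacol borate ester 11 (not isolated)
Conditions: [Ir(cod)(PPh2Me)2]PF6 (2 mol %; activated with H2, then degassed), CH2Cl2, rt; then 9, (R)-TRIP [(R)-3,3′-bis(2,4,6-triisopropylphenyl)-1,1′-binaphthyl-2,2′-diyl hydrogen phosphate] (5 mol %), 4 Å MS, toluene, −30 → 0 °C; aq NaHCO3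
Reagents that add atoms: none
Why: A cationic iridium hydride moves the C=C bond of 7 by addition and β-hydride elimination out of conjugation with boron into conjugation with O4′, and this catalyst type gives the trans enol ether, so 10 is the (E)-γ-aryloxyallylboronate. Boronate 10 then adds to aldehyde 9 through its γ-carbon (the future C8) in a closed six-membered chair transition state (allylboration, SE2′), with the chiral phosphoric acid hydrogen-bonded to a pinacol oxygen and to the formyl hydrogen. The closest known reaction type is the chiral-phosphoric-acid-catalysed allylboration of aryl aldehydes with (E)-γ-alkoxyallyl and (E)-crotyl pinacolboronates, including its one-flask combination with iridium-catalysed alkene transposition of 1-alkenylboronates. No ring is closed. The C7/C8 relation follows from geometry: with the aryl group of 9 equatorial and the E-configured aryloxy group equatorial, C7–OH and C8–OAr come out anti, which is the erythro series. The absolute sense is set by the catalyst, since (R)-TRIP is expected to expose the re face of the aldehyde, which gives 7S and with it 8R, while C8′ is a spectator. The step needs E geometry in 10, γ- over α-attack and a catalysed rate that outruns the uncatalysed one; these are secured by the trans-selective isomerisation catalyst, the inherent allyl transposition of boron, and the low background reactivity of pinacol γ-oxyallylboronates together with the electron-poor acetoxy aldehyde. Aqueous work-up hydrolyses the O–B bond of 11.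

Step 8
Reactants: 12 (2S)-3-[4-({(1S,2R)-1-[4-(acetyloxy)-3,5-dimethoxyphenyl]-1-hydroxybut-3-en-2-yl}oxy)-3,5-dimethoxyphenyl]propane-1,2-diyl diacetate
Product: 16 (1S,2R)-2-{4-[(2S)-2,3-dihydroxypropyl]-2,6-dimethoxyphenoxy}-1-(4-hydroxy-3,5-dimethoxyphenyl)propane-1,3-diol, via ozonide 13 (not isolated), via hydroxy aldehyde 14 (not isolated), via triacetate diol 15 (not isolated)
Conditions: O3, CH2Cl2, −78 °C (Sudan Red 7B end point); NaBH4, MeOH, −78 → 0 °C; K2CO3 (0.3 equiv), MeOH, rt, Ar; AcOH to pH 6
Reagents that add atoms: ozone, [O-][O+]=O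
Why: Ozonolysis with reductive work-up excises the extra vinyl carbon and turns C9 into CH2OH; hydride reduces aldehyde 14 at low temperature before enolisation or retro-aldol cleavage can touch C8 or C7. Zemplén-type methanolysis then removes the three acetates without acid, so the p-hydroxybenzyl carbinol at C7 is never exposed to ionising conditions; no stereocentre is involved in any bond change.

## Compound list

1 | 4-allyl-2,6-dimethoxyphenol (methoxyeugenol) | C=CCc1cc(OC)c(O)c(OC)c1 | starting material
2 | 3-bromoprop-1-yne (propargyl bromide) | C#CCBr | starting material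
3 | 1,3-dimethoxy-5-(prop-2-en-1-yl)-2-(prop-2-yn-1-yloxy)benzene | C=CCc1cc(OC)c(OCC#C)c(OC)c1 | intermediate
4 | rac-2-{[3,5-dimethoxy-4-(prop-2-yn-1-yloxy)phenyl]methyl}oxirane | C#CCOc1c(OC)cc(CC2CO2)cc1OC | intermediate
5 | (2S)-3-[3,5-dimethoxy-4-(prop-2-yn-1-yloxy)phenyl]propane-1,2-diol | C#CCOc1c(OC)cc(C[C@H](O)CO)cc1OC | intermediate
6 | (2S)-3-[3,5-dimethoxy-4-(prop-2-yn-1-yloxy)phenyl]propane-1,2-diyl diacetate | C#CCOc1c(OC)cc(C[C@H](OC(C)=O)COC(C)=O)cc1OC | intermediate
7 | (2S)-3-(3,5-dimethoxy-4-{[(2E)-3-(4,4,5,5-tetramethyl-1,3,2-dioxaborolan-2-yl)prop-2-en-1-yl]oxy}phenyl)propane-1,2-diyl diacetate | CC1(C)OB(/C=C/COc2c(OC)cc(C[C@H](OC(C)=O)COC(C)=O)cc2OC)OC1(C)C | intermediate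
8 | 4-hydroxy-3,5-dimethoxybenzaldehyde (syringaldehyde) | COc1cc(C=O)cc(OC)c1O | starting material
9 | 4-formyl-2,6-dimethoxyphenyl acetate | COc1cc(C=O)cc(OC)c1OC(C)=O | intermediate
10 | (2S)-3-(3,5-dimethoxy-4-{[(1E)-3-(4,4,5,5-tetramethyl-1,3,2-dioxaborolan-2-yl)prop-1-en-1-yl]oxy}phenyl)propane-1,2-diyl diacetate | CC1(C)OB(C/C=C/Oc2c(OC)cc(C[C@H](OC(C)=O)COC(C)=O)cc2OC)OC1(C)C | intermediate
11 | (2S)-3-[4-({(1S,2R)-1-[4-(acetyloxy)-3,5-dimethoxyphenyl]-1-[(4,4,5,5-tetramethyl-1,3,2-dioxaborolan-2-yl)oxy]but-3-en-2-yl}oxy)-3,5-dimethoxyphenyl]propane-1,2-diyl diacetate | COc1cc([C@H](OB2OC(C)(C)C(C)(C)O2)[C@@H](C=C)Oc2c(OC)cc(C[C@H](OC(C)=O)COC(C)=O)cc2OC)cc(OC)c1OC(C)=O | intermediate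
12 | (2S)-3-[4-({(1S,2R)-1-[4-(acetyloxy)-3,5-dimethoxyphenyl]-1-hydroxybut-3-en-2-yl}oxy)-3,5-dimethoxyphenyl]propane-1,2-diyl diacetate | COc1cc([C@H](O)[C@@H](C=C)Oc2c(OC)cc(C[C@H](OC(C)=O)COC(C)=O)cc2OC)cc(OC)c1OC(C)=O | intermediate
13 | (2S)-3-[4-({(1S,2S)-2-[4-(acetyloxy)-3,5-dimethoxyphenyl]-2-hydroxy-1-(1,2,4-trioxolan-3-yl)ethyl}oxy)-3,5-dimethoxyphenyl]propane-1,2-diyl diacetate (both epimers at the trioxolane carbon) | COc1cc([C@H](O)[C@@H](C2OOCO2)Oc2c(OC)cc(C[C@H](OC(C)=O)COC(C)=O)cc2OC)cc(OC)c1OC(C)=O | intermediate
14 | (2S)-3-[4-({(2S,3S)-3-[4-(acetyloxy)-3,5-dimethoxyphenyl]-3-hydroxy-1-oxopropan-2-yl}oxy)-3,5-dimethoxyphenyl]propane-1,2-diyl diacetate | COc1cc([C@H](O)[C@@H](C=O)Oc2c(OC)cc(C[C@H](OC(C)=O)COC(C)=O)cc2OC)cc(OC)c1OC(C)=O | intermediate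
15 | (2S)-3-[4-({(1S,2R)-1-[4-(acetyloxy)-3,5-dimethoxyphenyl]-1,3-dihydroxypropan-2-yl}oxy)-3,5-dimethoxyphenyl]propane-1,2-diyl diacetate | COc1cc([C@H](O)[C@@H](CO)Oc2c(OC)cc(C[C@H](OC(C)=O)COC(C)=O)cc2OC)cc(OC)c1OC(C)=O | intermediate
16 | (1S,2R)-2-{4-[(2S)-2,3-dihydroxypropyl]-2,6-dimethoxyphenoxy}-1-(4-hydroxy-3,5-dimethoxyphenyl)propane-1,3-diol | COc1cc([C@H](O)[C@@H](CO)Oc2c(OC)cc(C[C@H](O)CO)cc2OC)cc(OC)c1O | target

## Step count and risk

Total: 8 steps. Longest linear sequence: 7 steps (steps 1–5, 7, 8); step 6 is a one-step side branch.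

**Step 7 (key step).**
- What may go wrong: loss of facial control at the aldehyde, because the 2,6-dimethoxyaryl group on the γ-oxygen is much larger than the alkoxy groups for which this catalysis is established and may not fit the catalyst pocket. Acid-promoted protonation of the electron-rich enol ether of 10 before it adds is the second concern.
- Fallback: this changes C8 from an allylmetal carbon to an enamine carbon. It sets out from 7 and 9. Ozonolysis of 7 (O3, CH2Cl2, −78 °C; Me2S) would give the aryloxyacetaldehyde F1, which is added slowly to an excess of 9 with (S)-proline (DMF, 4 °C). This is an anti-selective direct cross-aldol reaction of an α-oxyaldehyde; the E-enamine of F1 should attack the re face of 9 and give hydroxy aldehyde 14. The fallback rejoins the route at 14 and continues with the borohydride and methanolysis stages of step 8, any syn isomer being removed at the stage of 15.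

**Step 8.**
- What may go wrong: oxidation of the trialkoxyarene of ring B by ozone in competition with the terminal alkene, or retro-aldol cleavage and epimerisation of 14 if hydride delivery lags behind its formation.
- Fallback: replace ozonolysis by osmylation and glycol cleavage. It sets out from 12. Dihydroxylation (K2OsO2(OH)4 cat., N-methylmorpholine N-oxide, acetone/H2O) would give the triol F2, and NaIO4 (THF/pH 7 buffer, 0 °C) would cleave it to 14, where the route is rejoined.

**Step 3.**
- What may go wrong: insufficient discrimination between the enantiomers of 4. The ee of a diol product is fixed by the selectivity factor and cannot be raised by conversion, and the resulting C8′ epimer of 16 is a remote diastereomer that could not be removed later.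
- Fallback: harvest the unreacted epoxide instead of the diol. It sets out from 4. The resolution is run with the antipodal (S,S)-(salen)Co(OAc) and 0.60 equiv of water, so that the (R)-epoxide is consumed and the ee of the survivor rises with conversion. The recovered (S)-epoxide F3 is opened at its terminal carbon by acetate (Bu4NOAc cat., Ac2O, 80 °C), which gives diacetate 6 directly with C8′ untouched; the route is rejoined at 6.

## Further compounds

F1 | step 7 | (2S)-3-[3,5-dimethoxy-4-(2-oxoethoxy)phenyl]propane-1,2-diyl diacetate | O=CCOc1c(OC)cc(C[C@H](OC(C)=O)COC(C)=O)cc1OC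
F2 | step 8 | (2S)-3-[4-({(1S,2S)-1-[4-(acetyloxy)-3,5-dimethoxyphenyl]-1,3,4-trihydroxybutan-2-yl}oxy)-3,5-dimethoxyphenyl]propane-1,2-diyl diacetate (both epimers at C3 of the butane chain) | COc1cc([C@H](O)[C@@H](C(O)CO)Oc2c(OC)cc(C[C@H](OC(C)=O)COC(C)=O)cc2OC)cc(OC)c1OC(C)=O
F3 | step 3 | (2S)-2-{[3,5-dimethoxy-4-(prop-2-yn-1-yloxy)phenyl]methyl}oxirane | C#CCOc1c(OC)cc(C[C@H]2CO2)cc1OC
A1 | alternative 1 | ethyl (2E)-3-[4-(benzyloxy)-3,5-dimethoxyphenyl]prop-2-enoate | CCOC(=O)/C=C/c1cc(OC)c(OCc2ccccc2)c(OC)c1
A2 | alternative 1 | ethyl (2R,3S)-3-[4-(benzyloxy)-3,5-dimethoxyphenyl]-2,3-dihydroxypropanoate | COc1cc([C@H](O)[C@@H](O)C(=O)OCC)cc(OC)c1OCc1ccccc1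
A3 | alternative 1 | 4-{[(4S)-2,2-dimethyl-1,3-dioxolan-4-yl]methyl}-2,6-dimethoxyphenol | COc1cc(C[C@H]2COC(C)(C)O2)cc(OC)c1O
A4 | alternative 1 | ethyl (2S,3S)-3-[4-(benzyloxy)-3,5-dimethoxyphenyl]-2-(4-{[(4S)-2,2-dimethyl-1,3-dioxolan-4-yl]methyl}-2,6-dimethoxyphenoxy)-3-hydroxypropanoate | COc1cc([C@H](O)[C@@H](C(=O)OCC)Oc2c(OC)cc(C[C@H]3COC(C)(C)O3)cc2OC)cc(OC)c1OCc1ccccc1
A5 | alternative 2 | ethyl (2RS)-3-[4-(benzyloxy)-3,5-dimethoxyphenyl]-2-(4-{[(4S)-2,2-dimethyl-1,3-dioxolan-4-yl]methyl}-2,6-dimethoxyphenoxy)-3-oxopropanoate | CCOC(=O)C(Oc1c(OC)cc(C[C@H]2COC(C)(C)O2)cc1OC)C(=O)c1cc(OC)c(OCc2ccccc2)c(OC)c1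
A6 | alternative 2 | ethyl (2R,3S)-3-[4-(benzyloxy)-3,5-dimethoxyphenyl]-2-(4-{[(4S)-2,2-dimethyl-1,3-dioxolan-4-yl]methyl}-2,6-dimethoxyphenoxy)-3-hydroxypropanoate | COc1cc([C@H](O)[C@H](C(=O)OCC)Oc2c(OC)cc(C[C@H]3COC(C)(C)O3)cc2OC)cc(OC)c1OCc1ccccc1
A7 | alternative 3 | 4-[(1E)-3-hydroxyprop-1-en-1-yl]-2,6-dimethoxyphenol (sinapyl alcohol) | COc1cc(/C=C/CO)cc(OC)c1O
A8 | alternative 3 | 4-[(2RS)-2-(4-{[(4S)-2,2-dimethyl-1,3-dioxolan-4-yl]methyl}-2,6-dimethoxyphenoxy)-3-hydroxypropylidene]-2,6-dimethoxycyclohexa-2,5-dien-1-one | COC1=CC(=CC(CO)Oc2c(OC)cc(C[C@H]3COC(C)(C)O3)cc2OC)C=C(OC)C1=O
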